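Start from the south run and reckon what stays, not what forms.

| setting | south-east | south | flask |
|---|---|---|---|
| J | 0.48 M (in portions, 3) | 0.48 M (in portions, 3) | 0.48 M (in portions, 3) |
| G | 0.528 M | 0.26 M | 0.528 M |
| remark | the very flask that is asked about, followed so far; portions every 80 min | run made earlier; portions every 80 min | the portions of J follow each other after 80 min, the first at the start |
| time |  |  | 15 d |

| run | time / d | J / % | L / % | D / % |
|---|---|---|---|---|
| south-east | 0.500 | 50.5 | 15.9 | 2.0 |
| south-east | 1.04 | 21.6 | 37.2 | 9.2 |
| south-east | 1.67 | 7.8 | 47.5 | 18.3 |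
| south-east | 2.08 | 4.0 | 48.9 | 22.5 |
| south-east | 2.50 | 2.2 | 49.5 | 26.6 |
| south-east | 3.00 | 1.1 | 49.9 | 28.6 |
| south | 0.833 | 29.6 | 32.7 | 6.2 |
| south | 1.25 | 16.3 | 45.5 | 13.4 |
| south | 2.50 | 3.2 | 55.0 | 28.2 |
| south | 4.00 | 0 | 54.6 | 33.4 |
| south | 6.00 | 0.2 | 54.7 | 34.2 |
| south | 10.0 | 0 | 54.5 | 34.3 |

(readings scatter by 0.3 percentage points)

- the reaction counts as stopped when no species that holds the J changes by six tenths of a point or more over the second half of the time

1. why nothing more happens at 15 d, or that something still does (all of J has reacted / G has run out first / it is still moving / forward and back rates have come level)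
2. share of the J used up at 15 d
3. L at 15 d, in percent of the J charged
4. D at 15 d, in percent of the J charged

The flask asked about is the south-east run carried on to 15 d. Its J falls from 21.6 % to 1.1 % between 1.04 d and 3.00 d, a first-order constant of 1.52 /d. So J halves every 0.456 d, short against the time, and we put the conversion at >99.9 %.

But in the south run at 10.0 d, J reads 0 %, and L and D stand at 54.5 % and 34.3 %, flat within the scatter since 6.00 d, so 11.2 % of the J is held by neither. The south and south-east recipes differ in G, so, with J and its portions held, we take the share lost per share kept as proportional to charged G and carry the loss coefficient, that share per molar of charged G (a selectivity factor), read from the south run as 0.485 /M.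

At [G] = 0.528 M in the flask asked about, we reckon the fraction kept at 79.6 %, so the loss at 20.4 %; the south-east gap reads 20.4 % at 3.00 d, a reading taken while J still stands at 1.1 %. The late south readings give D/L = 0.629, so we reckon L at 48.9 % and D at 30.8 %.

The forecast differs and stands higher on D: all of J has reacted, conversion 100 %, L 50.2 %, D 32 %, with “the gap seems to level near 18–19, probably larger with more G”.

The flask gives all of J has reacted, conversion 100 %, L 49.1 % and D 30.9 %, so the forecast held.

    J → E (k = 1.80 × 10⁻⁵ /s)
    E → L (k = 2.50 × 10⁻⁵ /s)
    G + E → Z (k = 1.30 × 10⁻⁵ /M/s)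
    L ⇌ D (K = 0.630, k = 8.20 × 10⁻⁶ /s)

In this flask E goes to L at 2.5 × 10⁻⁵ /s and, at charged [G], to Z at 6.86 × 10⁻⁶ /s, which is slower, and Z ends at 19.9 %, a lost-to-kept ratio of 0.249 where the loss coefficient gave 0.256. For a neighbour charged with 2.1 M of G, the coefficient keeps 49.5 %, and that neighbour ends with L 30.3 %, D 19.1 % and Z 50.7 %.

The data stem from a simulated flask from invented constants; scatter was added.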